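**Strategy.** Ring B is a pentasubstituted resorcinol (oxygen on C3' and C5', hydrogen only on C4') whose C1' holds benzofuran C2 between the C2' prenyl group and C6'. This ring is built by one [4+2] cycloaddition–aromatization: a 4-prenyl 1-methoxy-1,3-bis(silyloxy)diene and a 2-benzofuranyl alkynyl ketone form C1'–C2' and C5'–C6', so the crowded biaryl bond is never coupled; it is the alkyne–benzofuran bond. The 3-methylbut-2-enoyl group left on C6' beside O5' later closes the chroman. The diene carries tert-butyldimethylsilyl on O3 and trimethylsilyl on O1, so O3' emerges protected and O5' free; ring A carries silyl ethers throughout.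

Key step: step 12

Remark: the silyl enol ether of the keto ester and the ketene acetal double bond of the diene are taken as geometric mixtures; both elements vanish in ring B, and only the 3Z geometry of the diene matters.

Abbreviation: BF = the 6-(tert-butyldimethylsilyloxy)-7-(2-methylbut-3-en-2-yl)-4-(triisopropylsilyloxy)benzofuran-2-yl group.

**Step 1**
Reactants: 1 methyl acetoacetate; 2 prenyl bromide (1-bromo-3-methylbut-2-ene)
Product: 4 methyl 7-methyl-3-oxooct-6-enoate, via dianion 3 (not isolated)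
Conditions: NaH, THF, 0 °C; n-BuLi, 0 °C; then 2, 0 °C → rt; aq. HCl work-up
Reagents that add atoms: none
Why: Double deprotonation gives the dianion, whose more basic terminal (γ) carbon is alkylated by the primary allylic bromide in an SN2 reaction (acetoacetate dianion γ-alkylation).

**Step 2**
Reactants: 4 methyl 7-methyl-3-oxooct-6-enoate
Product: 5 methyl 3-(tert-butyldimethylsilyloxy)-7-methylocta-2,6-dienoate (2E/2Z mixture)
Conditions: TBSOTf, Et3N, CH2Cl2, 0 °C
Reagents that add atoms: tert-butyldimethylsilyl trifluoromethanesulfonate, CC(C)(C)[Si](C)(C)OS(=O)(=O)C(F)(F)F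
Why: Soft enolization of the β-keto ester with silyl triflate and amine should give the conjugated O-silyl enol ether (silyl enol ether formation), the robust silyl group being placed on the oxygen that becomes O3'.

**Step 3**
Reactants: 5 methyl 3-(tert-butyldimethylsilyloxy)-7-methylocta-2,6-dienoate
Product: 7 (3Z)-3-(tert-butyldimethylsilyloxy)-1-methoxy-7-methyl-1-(trimethylsilyloxy)octa-1,3,6-triene, via lithium dienolate 6 (not isolated)
Conditions: LiN(i-Pr)2 (commercial solution), THF, −78 °C; Me3SiCl, −78 °C → rt; pentane, filtration, used crude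
Reagents that add atoms: chlorotrimethylsilane, C[Si](C)(C)Cl
Why: Kinetic γ-deprotonation at C4 and O-silylation of the ester dienolate should give the 1-methoxy-1,3-bis(silyloxy)diene (silyl ketene acetal formation), the 3Z isomer being favoured because it avoids allylic strain between C5 and the ketene acetal.

**Step 4**
Reactants: 8 4,6-dihydroxybenzofuran-3(2H)-one; 2 prenyl bromide
Product: 9 4-hydroxy-6-(3-methylbut-2-en-1-yloxy)benzofuran-3(2H)-one
Conditions: K2CO3 (1.1 equiv), DMF, 0 °C → rt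
Reagents that add atoms: none
Why: Williamson etherification should occur at the more acidic C6 hydroxyl (para to the carbonyl), because the C4 hydroxyl is held in a hydrogen bond to the C3 ketone.

**Step 5**
Reactants: 9 4-hydroxy-6-(3-methylbut-2-en-1-yloxy)benzofuran-3(2H)-one
Product: 10 6-(3-methylbut-2-en-1-yloxy)-4-(triisopropylsilyloxy)benzofuran-3(2H)-one
Conditions: i-Pr3SiCl, imidazole, DMF, rt → 40 °C
Reagents that add atoms: chlorotriisopropylsilane, CC(C)[Si](Cl)(C(C)C)C(C)C
Why: Imidazole-promoted silylation of the remaining phenol; the bulky triisopropylsilyl ether is chosen to screen C5 in the Claisen step and to resist migration and base.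

**Step 6**
Reactants: 10 6-(3-methylbut-2-en-1-yloxy)-4-(triisopropylsilyloxy)benzofuran-3(2H)-one
Product: 12 6-(3-methylbut-2-en-1-yloxy)-4-(triisopropylsilyloxy)benzofuran, via benzylic alcohol 11 (not isolated)
Conditions: NaBH4, THF/MeOH, 0 °C → rt; then 1 M HCl to pH 2, 0 °C → rt
Reagents that add atoms: none
Why: Borohydride reduction of the aryl ketone gives a benzylic alcohol on a trioxygenated ring, which should lose water under mild acid to the aromatic benzofuran (reduction–dehydration of a benzofuran-3(2H)-one).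

**Step 7**
Reactants: 12 6-(3-methylbut-2-en-1-yloxy)-4-(triisopropylsilyloxy)benzofuran
Product: 14 7-(2-methylbut-3-en-2-yl)-4-(triisopropylsilyloxy)benzofuran-6-ol, via trimethylsilyl ether 13 (not isolated)
Conditions: N,O-bis(trimethylsilyl)acetamide (BSA, 2 equiv), N,N-diethylaniline, 190 °C, sealed tube; then MeOH, citric acid, rt
Reagents that add atoms: none
Why: Aromatic Claisen rearrangement transfers the prenyl group with allylic inversion to an ortho carbon, C7 being preferred over C5 because the C6–C7 bond of a benzofuran has the higher double-bond character and C5 is screened by the triisopropylsilyloxy group, while in situ O-silylation by BSA removes the phenolic hydrogen needed for the abnormal Claisen pathway.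

**Step 8**
Reactants: 14 7-(2-methylbut-3-en-2-yl)-4-(triisopropylsilyloxy)benzofuran-6-ol
Product: 15 6-(tert-butyldimethylsilyloxy)-7-(2-methylbut-3-en-2-yl)-4-(triisopropylsilyloxy)benzofuran
Conditions: TBSOTf, 2,6-lutidine, CH2Cl2, 0 °C → rt
Reagents that add atoms: tert-butyldimethylsilyl trifluoromethanesulfonate, CC(C)(C)[Si](C)(C)OS(=O)(=O)C(F)(F)F
Why: A silyl triflate with a hindered pyridine base should silylate even a phenol with an ortho tert-alkyl group (silyl ether formation).

**Step 9**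
Reactants: 15 6-(tert-butyldimethylsilyloxy)-7-(2-methylbut-3-en-2-yl)-4-(triisopropylsilyloxy)benzofuran
Product: 17 6-(tert-butyldimethylsilyloxy)-7-(2-methylbut-3-en-2-yl)-4-(triisopropylsilyloxy)benzofuran-2-carbaldehyde, via 2-lithiobenzofuran 16 (not isolated)
Conditions: n-BuLi, THF, −78 °C; DMF, −78 → 0 °C; H2O work-up
Reagents that add atoms: N,N-dimethylformamide, CN(C)C=O
Why: The C2 hydrogen is the most acidic ring hydrogen of a benzofuran and silyloxy groups are poor directors, so deprotonation at C2 and trapping with DMF should give the 2-carbaldehyde (lithiation–formylation).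

**Step 10**
Reactants: 17 6-(tert-butyldimethylsilyloxy)-7-(2-methylbut-3-en-2-yl)-4-(triisopropylsilyloxy)benzofuran-2-carbaldehyde
Product: 18 6-(tert-butyldimethylsilyloxy)-2-ethynyl-7-(2-methylbut-3-en-2-yl)-4-(triisopropylsilyloxy)benzofuran
Conditions: Me3SiCHN2, LiN(i-Pr)2 (commercial solution), THF, −78 °C; then 17, −78 °C → rt; H2O work-up
Reagents that add atoms: trimethylsilyldiazomethane, C[Si](C)(C)C=[N+]=[N-]
Why: Colvin rearrangement: lithiated trimethylsilyldiazomethane adds to the aldehyde, a Peterson-type elimination and loss of N2 give an alkylidene carbene, and its 1,2-hydrogen shift gives the terminal alkyne under aprotic conditions that spare the aryl silyl ethers.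

**Step 11**
Reactants: 18 6-(tert-butyldimethylsilyloxy)-2-ethynyl-7-(2-methylbut-3-en-2-yl)-4-(triisopropylsilyloxy)benzofuran; 19 3-methylbut-2-enoyl chloride
Product: 20 1-(BF)-5-methylhex-4-en-1-yn-3-one
Conditions: PdCl2(PPh3)2 (2 mol %), CuI (4 mol %), Et3N (1.5 equiv), THF, rt
Reagents that add atoms: none
Why: Acyl Sonogashira coupling: the acid chloride adds oxidatively to zerovalent palladium, the copper acetylide formed with CuI and Et3N transmetalates, and reductive elimination gives the ynone without over-addition.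

**Step 12**
Reactants: 20 1-(BF)-5-methylhex-4-en-1-yn-3-one; 7 (3Z)-3-(tert-butyldimethylsilyloxy)-1-methoxy-7-methyl-1-(trimethylsilyloxy)octa-1,3,6-triene
Product: 23 1-[2-(BF)-4-(tert-butyldimethylsilyloxy)-6-hydroxy-3-(3-methylbut-2-en-1-yl)phenyl]-3-methylbut-2-en-1-one, via cycloadduct 21 (not isolated), via aryl trimethylsilyl ether 22 (not isolated)
Conditions: 7 (2.5 equiv), toluene (1 M), 90 °C, sealed tube; then 0.5 M HCl, THF, 0 °C
Reagents that add atoms: none
Why: The electron-rich diene 7 bonds through its C4 terminus (largest HOMO coefficient, prenyl group turned outward in the s-cis form of the 3Z isomer) to the benzofuran-bearing β-carbon of ynone 20, and its ketene acetal carbon C1 bonds to the α-carbon, in a concerted but strongly asynchronous normal-demand Diels–Alder reaction that may shade into Michael addition followed by ring closure. The closest known reaction type is the cycloaddition–aromatization of 1-alkoxy-1,3-bis(silyloxy)butadienes with aryl alkynyl ketones to biaryl resorcinols. Ring B is closed by the [4+2] cycloaddition itself (in the stepwise limit by 6-exo-trig attack of the allenolate α-carbon on the silyloxy oxocarbenium carbon C1), giving 1,4-cyclohexadiene 21, which loses methanol across C1 and C4 to arene 22. The two sp3 centres of 21 form without control and are erased on aromatization, so no stereocentre survives. The step needs regioselectivity, secured by the matched polarity of diene C4 and ynone Cβ, and chemoselectivity for the triple bond, secured by the poor dienophilicity of the β,β-dimethyl enone and the absence of any Lewis acid that could trigger 1,2-addition. The dilute acid of the work-up should cleave only the labile aryl trimethylsilyl ether ortho to the ketone, leaving O5' free and O3' protected.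

**Step 13**
Reactants: 23 1-[2-(BF)-4-(tert-butyldimethylsilyloxy)-6-hydroxy-3-(3-methylbut-2-en-1-yl)phenyl]-3-methylbut-2-en-1-one
Product: 24 5-(BF)-7-(tert-butyldimethylsilyloxy)-2,2-dimethyl-6-(3-methylbut-2-en-1-yl)chroman-4-one
Conditions: K2CO3 (0.3 equiv), acetone, rt → 40 °C
Reagents that add atoms: none
Why: Phenoxide O5' should add to the β-carbon of the adjacent β,β-dimethyl enone in a 6-endo-trig oxa-Michael reaction favoured by the gem-dimethyl effect, and no stereocentre is formed.

**Step 14**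
Reactants: 24 5-(BF)-7-(tert-butyldimethylsilyloxy)-2,2-dimethyl-6-(3-methylbut-2-en-1-yl)chroman-4-one
Product: 25 5-(BF)-7-(tert-butyldimethylsilyloxy)-2,2-dimethyl-6-(3-methylbut-2-en-1-yl)chroman-4-ol (racemic)
Conditions: NaBH4, THF/EtOH, 0 °C → rt; H2O work-up
Reagents that add atoms: none
Why: Borohydride 1,2-reduction of the chroman-4-one carbonyl should give the secondary benzylic alcohol as a racemate, whose stereocentre is removed in the next step.

**Step 15**
Reactants: 25 5-(BF)-7-(tert-butyldimethylsilyloxy)-2,2-dimethyl-6-(3-methylbut-2-en-1-yl)chroman-4-ol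
Product: 26 6-(tert-butyldimethylsilyloxy)-2-[7-(tert-butyldimethylsilyloxy)-2,2-dimethyl-6-(3-methylbut-2-en-1-yl)chroman-5-yl]-7-(2-methylbut-3-en-2-yl)-4-(triisopropylsilyloxy)benzofuran
Conditions: Et3SiH (5 equiv), CF3CO2H (3 equiv), CH2Cl2, −40 → 0 °C
Reagents that add atoms: none
Why: Ionic hydrogenation: acid ionizes the benzylic alcohol to a cation stabilized by the ortho ring oxygen and the para silyloxy group and Et3SiH transfers hydride to it, while at low temperature the prenyl and 1,1-dimethylallyl groups, whose neighbouring phenols are all silylated, should stay unprotonated.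

**Step 16**
Reactants: 26 6-(tert-butyldimethylsilyloxy)-2-[7-(tert-butyldimethylsilyloxy)-2,2-dimethyl-6-(3-methylbut-2-en-1-yl)chroman-5-yl]-7-(2-methylbut-3-en-2-yl)-4-(triisopropylsilyloxy)benzofuran
Product: 27 artopetelin C, 2-[7-hydroxy-2,2-dimethyl-6-(3-methylbut-2-en-1-yl)chroman-5-yl]-7-(2-methylbut-3-en-2-yl)benzofuran-4,6-diol
Conditions: Bu4NF (3.5 equiv), AcOH (3.5 equiv), THF, 0 °C → rt, argon
Reagents that add atoms: none
Why: Fluoride should cleave all three aryl silyl ethers (desilylation driven by Si–F bond formation), and acetic acid buffers the phenoxides so that the two allyl groups and the air-sensitive polyphenol survive.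

**Compound list**

1 | methyl acetoacetate | COC(=O)CC(C)=O | starting material
2 | prenyl bromide (1-bromo-3-methylbut-2-ene) | CC(C)=CCBr | starting material
3 | sodium lithium dianion of methyl acetoacetate | C=C([O-])C=C([O-])OC.[Na+].[Li+] | intermediate (not isolated)
4 | methyl 7-methyl-3-oxooct-6-enoate | COC(=O)CC(=O)CCC=C(C)C | intermediate
5 | methyl 3-(tert-butyldimethylsilyloxy)-7-methylocta-2,6-dienoate (2E/2Z mixture) | COC(=O)C=C(CCC=C(C)C)O[Si](C)(C)C(C)(C)C | intermediate
6 | lithium (3Z)-3-(tert-butyldimethylsilyloxy)-1-methoxy-7-methylocta-1,3,6-trien-1-olate | COC([O-])=C/C(O[Si](C)(C)C(C)(C)C)=C/CC=C(C)C.[Li+] | intermediate (not isolated)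
7 | (3Z)-3-(tert-butyldimethylsilyloxy)-1-methoxy-7-methyl-1-(trimethylsilyloxy)octa-1,3,6-triene (C1=C2 geometry mixed) | COC(O[Si](C)(C)C)=C/C(O[Si](C)(C)C(C)(C)C)=C/CC=C(C)C | intermediate
8 | 4,6-dihydroxybenzofuran-3(2H)-one | O=C1COc2cc(O)cc(O)c21 | starting material
9 | 4-hydroxy-6-(3-methylbut-2-en-1-yloxy)benzofuran-3(2H)-one | O=C1COc2cc(OCC=C(C)C)cc(O)c21 | intermediate
10 | 6-(3-methylbut-2-en-1-yloxy)-4-(triisopropylsilyloxy)benzofuran-3(2H)-one | O=C1COc2cc(OCC=C(C)C)cc(O[Si](C(C)C)(C(C)C)C(C)C)c21 | intermediate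
11 | 6-(3-methylbut-2-en-1-yloxy)-4-(triisopropylsilyloxy)-2,3-dihydrobenzofuran-3-ol (racemic) | OC1COc2cc(OCC=C(C)C)cc(O[Si](C(C)C)(C(C)C)C(C)C)c21 | intermediate (not isolated)
12 | 6-(3-methylbut-2-en-1-yloxy)-4-(triisopropylsilyloxy)benzofuran | CC(C)=CCOc1cc(O[Si](C(C)C)(C(C)C)C(C)C)c2ccoc2c1 | intermediate
13 | 7-(2-methylbut-3-en-2-yl)-4-(triisopropylsilyloxy)-6-(trimethylsilyloxy)benzofuran | C=CC(C)(C)c1c(O[Si](C)(C)C)cc(O[Si](C(C)C)(C(C)C)C(C)C)c2ccoc12 | intermediate (not isolated)
14 | 7-(2-methylbut-3-en-2-yl)-4-(triisopropylsilyloxy)benzofuran-6-ol | C=CC(C)(C)c1c(O)cc(O[Si](C(C)C)(C(C)C)C(C)C)c2ccoc12 | intermediate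
15 | 6-(tert-butyldimethylsilyloxy)-7-(2-methylbut-3-en-2-yl)-4-(triisopropylsilyloxy)benzofuran | C=CC(C)(C)c1c(O[Si](C)(C)C(C)(C)C)cc(O[Si](C(C)C)(C(C)C)C(C)C)c2ccoc12 | intermediate
16 | 2-lithio derivative of 15 (BF–Li) | C=CC(C)(C)c1c(O[Si](C)(C)C(C)(C)C)cc(O[Si](C(C)C)(C(C)C)C(C)C)c2cc([Li])oc12 | intermediate (not isolated)
17 | 6-(tert-butyldimethylsilyloxy)-7-(2-methylbut-3-en-2-yl)-4-(triisopropylsilyloxy)benzofuran-2-carbaldehyde | C=CC(C)(C)c1c(O[Si](C)(C)C(C)(C)C)cc(O[Si](C(C)C)(C(C)C)C(C)C)c2cc(C=O)oc12 | intermediate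
18 | 6-(tert-butyldimethylsilyloxy)-2-ethynyl-7-(2-methylbut-3-en-2-yl)-4-(triisopropylsilyloxy)benzofuran | C=CC(C)(C)c1c(O[Si](C)(C)C(C)(C)C)cc(O[Si](C(C)C)(C(C)C)C(C)C)c2cc(C#C)oc12 | intermediate
19 | 3-methylbut-2-enoyl chloride | CC(C)=CC(=O)Cl | starting material
20 | 1-(BF)-5-methylhex-4-en-1-yn-3-one | C=CC(C)(C)c1c(O[Si](C)(C)C(C)(C)C)cc(O[Si](C(C)C)(C(C)C)C(C)C)c2cc(C#CC(=O)C=C(C)C)oc12 | intermediate
21 | 1-[2-(BF)-4-(tert-butyldimethylsilyloxy)-6-methoxy-3-(3-methylbut-2-en-1-yl)-6-(trimethylsilyloxy)cyclohexa-1,4-dien-1-yl]-3-methylbut-2-en-1-one (racemic diastereomer mixture) | C=CC(C)(C)c1c(O[Si](C)(C)C(C)(C)C)cc(O[Si](C(C)C)(C(C)C)C(C)C)c2cc(C3=C(C(=O)C=C(C)C)C(OC)(O[Si](C)(C)C)C=C(O[Si](C)(C)C(C)(C)C)C3CC=C(C)C)oc12 | intermediate (not isolated)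
22 | 1-[2-(BF)-4-(tert-butyldimethylsilyloxy)-3-(3-methylbut-2-en-1-yl)-6-(trimethylsilyloxy)phenyl]-3-methylbut-2-en-1-one | C=CC(C)(C)c1c(O[Si](C)(C)C(C)(C)C)cc(O[Si](C(C)C)(C(C)C)C(C)C)c2cc(-c3c(CC=C(C)C)c(O[Si](C)(C)C(C)(C)C)cc(O[Si](C)(C)C)c3C(=O)C=C(C)C)oc12 | intermediate (not isolated)
23 | 1-[2-(BF)-4-(tert-butyldimethylsilyloxy)-6-hydroxy-3-(3-methylbut-2-en-1-yl)phenyl]-3-methylbut-2-en-1-one | C=CC(C)(C)c1c(O[Si](C)(C)C(C)(C)C)cc(O[Si](C(C)C)(C(C)C)C(C)C)c2cc(-c3c(CC=C(C)C)c(O[Si](C)(C)C(C)(C)C)cc(O)c3C(=O)C=C(C)C)oc12 | intermediate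
24 | 5-(BF)-7-(tert-butyldimethylsilyloxy)-2,2-dimethyl-6-(3-methylbut-2-en-1-yl)chroman-4-one | C=CC(C)(C)c1c(O[Si](C)(C)C(C)(C)C)cc(O[Si](C(C)C)(C(C)C)C(C)C)c2cc(-c3c(CC=C(C)C)c(O[Si](C)(C)C(C)(C)C)cc4OC(C)(C)CC(=O)c34)oc12 | intermediate
25 | 5-(BF)-7-(tert-butyldimethylsilyloxy)-2,2-dimethyl-6-(3-methylbut-2-en-1-yl)chroman-4-ol (racemic) | C=CC(C)(C)c1c(O[Si](C)(C)C(C)(C)C)cc(O[Si](C(C)C)(C(C)C)C(C)C)c2cc(-c3c(CC=C(C)C)c(O[Si](C)(C)C(C)(C)C)cc4OC(C)(C)CC(O)c34)oc12 | intermediate
26 | 6-(tert-butyldimethylsilyloxy)-2-[7-(tert-butyldimethylsilyloxy)-2,2-dimethyl-6-(3-methylbut-2-en-1-yl)chroman-5-yl]-7-(2-methylbut-3-en-2-yl)-4-(triisopropylsilyloxy)benzofuran | C=CC(C)(C)c1c(O[Si](C)(C)C(C)(C)C)cc(O[Si](C(C)C)(C(C)C)C(C)C)c2cc(-c3c(CC=C(C)C)c(O[Si](C)(C)C(C)(C)C)cc4OC(C)(C)CCc34)oc12 | intermediate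
27 | artopetelin C | C=CC(C)(C)c1c(O)cc(O)c2cc(-c3c(CC=C(C)C)c(O)cc4OC(C)(C)CCc34)oc12 | target

**Step count.** Total: 16 steps. Longest linear sequence: 13 steps (8 → 27, steps 4–16); the diene branch (steps 1–3) joins at step 12.

**Steps most likely to fail**

1. Step 12. The cycloaddition may be slower than the thermal decay of diene 7 (oxygen-to-carbon silyl shift, hydrolysis), because both bonding termini are substituted and the ynone is deactivated by the electron-rich benzofuran. Fallback: change the dienophile to an alkynyl aldehyde and build the enone afterwards. Setting out from alkyne 18, deprotonation with n-BuLi (THF, −78 °C) gives the lithium acetylide F1, which DMF formylates to 3-(BF)prop-2-ynal F2, a smaller and more electrophilic dienophile. Heating F2 with diene 7 (toluene, 80 °C) and the acid work-up of step 12 should give, through the cycloadduct F3 and the aryl trimethylsilyl ether F4, 2-(BF)-4-(tert-butyldimethylsilyloxy)-6-hydroxy-3-(3-methylbut-2-en-1-yl)benzaldehyde F5. Addition of (CH3)2C=CHMgBr (2.2 equiv, THF, −78 → 0 °C) gives the allylic alcohol F6, which is oxidized without purification with MnO2 (CH2Cl2, rt) to rejoin the route at enone 23.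

2. Step 7. The allyl terminus may bond to C5 in competition with C7, and the electron-rich benzofuran or the crowded new phenol may degrade at the temperature of the rearrangement. Fallback: rearrange before the furan ring is aromatized. In ketone 10 the nucleus is deactivated, and conjugation of O1 with the C3 carbonyl through C7a fixes double-bond character in C6–C7, as in 7-allyloxychromones, which rearrange to C8. Setting out from ketone 10, heating in N,N-diethylaniline (180 °C) should give 6-hydroxy-7-(2-methylbut-3-en-2-yl)-4-(triisopropylsilyloxy)benzofuran-3(2H)-one F7. Silylation (TBSOTf, 2,6-lutidine, CH2Cl2) gives its tert-butyldimethylsilyl ether F8. Reduction with NaBH4 and acid dehydration as in step 6, through the 3-ol F9, rejoin the route at benzofuran 15.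

3. Step 15. The benzylic cation may be captured within the molecule by C3 of the neighbouring benzofuran (Friedel–Crafts closure of a five-membered ring), or the acid may protonate the prenyl double bond, before hydride transfer occurs. Fallback: an acid-free, anionic deoxygenation through a para-quinone methide. Setting out from alcohol 25, acetylation (Ac2O, pyridine, DMAP, CH2Cl2) gives the 4-acetate F10. Treatment with Bu4NF and NaBH4 (THF/EtOH, 0 °C → rt) frees the phenoxide at C3' (chroman C7), which expels acetate to a para-quinone methide that NaBH4 reduces at chroman C4. The ring A silyl ethers are cleaved in the same operation, so the sequence rejoins the route at target 27.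

**Further compounds**

F1 | step 12 | lithium acetylide of 18 (BF–C≡C–Li) | C=CC(C)(C)c1c(O[Si](C)(C)C(C)(C)C)cc(O[Si](C(C)C)(C(C)C)C(C)C)c2cc(C#C[Li])oc12
F2 | step 12 | 3-(BF)prop-2-ynal | C=CC(C)(C)c1c(O[Si](C)(C)C(C)(C)C)cc(O[Si](C(C)C)(C(C)C)C(C)C)c2cc(C#CC=O)oc12
F3 | step 12 | 2-(BF)-4-(tert-butyldimethylsilyloxy)-6-methoxy-3-(3-methylbut-2-en-1-yl)-6-(trimethylsilyloxy)cyclohexa-1,4-diene-1-carbaldehyde (racemic diastereomer mixture) | C=CC(C)(C)c1c(O[Si](C)(C)C(C)(C)C)cc(O[Si](C(C)C)(C(C)C)C(C)C)c2cc(C3=C(C=O)C(OC)(O[Si](C)(C)C)C=C(O[Si](C)(C)C(C)(C)C)C3CC=C(C)C)oc12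
F4 | step 12 | 2-(BF)-4-(tert-butyldimethylsilyloxy)-3-(3-methylbut-2-en-1-yl)-6-(trimethylsilyloxy)benzaldehyde | C=CC(C)(C)c1c(O[Si](C)(C)C(C)(C)C)cc(O[Si](C(C)C)(C(C)C)C(C)C)c2cc(-c3c(CC=C(C)C)c(O[Si](C)(C)C(C)(C)C)cc(O[Si](C)(C)C)c3C=O)oc12
F5 | step 12 | 2-(BF)-4-(tert-butyldimethylsilyloxy)-6-hydroxy-3-(3-methylbut-2-en-1-yl)benzaldehyde | C=CC(C)(C)c1c(O[Si](C)(C)C(C)(C)C)cc(O[Si](C(C)C)(C(C)C)C(C)C)c2cc(-c3c(CC=C(C)C)c(O[Si](C)(C)C(C)(C)C)cc(O)c3C=O)oc12
F6 | step 12 | 1-[2-(BF)-4-(tert-butyldimethylsilyloxy)-6-hydroxy-3-(3-methylbut-2-en-1-yl)phenyl]-3-methylbut-2-en-1-ol (racemic) | C=CC(C)(C)c1c(O[Si](C)(C)C(C)(C)C)cc(O[Si](C(C)C)(C(C)C)C(C)C)c2cc(-c3c(CC=C(C)C)c(O[Si](C)(C)C(C)(C)C)cc(O)c3C(O)C=C(C)C)oc12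
F7 | step 7 | 6-hydroxy-7-(2-methylbut-3-en-2-yl)-4-(triisopropylsilyloxy)benzofuran-3(2H)-one | O=C1COc2c(C(C)(C)C=C)c(O)cc(O[Si](C(C)C)(C(C)C)C(C)C)c21
F8 | step 7 | 6-(tert-butyldimethylsilyloxy)-7-(2-methylbut-3-en-2-yl)-4-(triisopropylsilyloxy)benzofuran-3(2H)-one | O=C1COc2c(C(C)(C)C=C)c(O[Si](C)(C)C(C)(C)C)cc(O[Si](C(C)C)(C(C)C)C(C)C)c21
F9 | step 7 | 6-(tert-butyldimethylsilyloxy)-7-(2-methylbut-3-en-2-yl)-4-(triisopropylsilyloxy)-2,3-dihydrobenzofuran-3-ol (racemic) | OC1COc2c(C(C)(C)C=C)c(O[Si](C)(C)C(C)(C)C)cc(O[Si](C(C)C)(C(C)C)C(C)C)c21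
F10 | step 15 | 5-(BF)-7-(tert-butyldimethylsilyloxy)-2,2-dimethyl-6-(3-methylbut-2-en-1-yl)chroman-4-yl acetate (racemic) | C=CC(C)(C)c1c(O[Si](C)(C)C(C)(C)C)cc(O[Si](C(C)C)(C(C)C)C(C)C)c2cc(-c3c(CC=C(C)C)c(O[Si](C)(C)C(C)(C)C)cc4OC(C)(C)CC(OC(C)=O)c34)oc12
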